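Its constants come from no measurement, and the outcome is calculated.

Set against a tank held on average as long, a closed flask should keep its target beside substrate for a shorter exposure, and the next charge hangs on that comparison.

all flasks: substrate 0.35 M

| charge | remark | time |
|---|---|---|
| blue | a single well-mixed tank run continuously and read at steady state, 25 h in it on average |  |
| violet | a closed flask charged with all of it at once and left for 25 h | 25 h |

    substrate ⇌ intermediate A (K1 = 0.163, k1 = 0.0686 h⁻¹)
    substrate ⇌ intermediate B (K2 = 0.44, k2 = 0.0430 h⁻¹)
    intermediate A ⇌ intermediate C (K3 = 2.73, k3 = 0.0758 h⁻¹)
    intermediate A ⇌ target (K4 = 2.7, k4 = 0.0369 h⁻¹)
    substrate + target → side product (k5 = 0.131 L mol⁻¹ h⁻¹)
    substrate → decomposition product (k6 = 1.51 × 10⁻⁵ h⁻¹)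

- in percentages every species weighs as the substrate in it: one side product counts as two
- the stated concentrations are those of everything mixed, before any reaction; amounts are the same in each set-up
- run time (violet): 25 h

1. the set-up with the highest share of target in all that became target or side product, at the outlet or at the end ("none" if the first two lie within 2 percentage points) (blue / violet / none)
2. share of target in all that became target or side product, at the outlet or at the end, blue
3. share of target in all that became target or side product, at the outlet or at the end, violet

I must choose the vessel for the next run. Substrate consumes target with a pseudo-first-order rate constant of 0.0458 h⁻¹ at the charged level, and the half-life of target by this step alone, the other concentrations as charged in violet, is 15 h, shorter than the 25 h in the vessel, so I reckon with this loss. I therefore carry the burn number N, the weight of side product made per weight of target held beside the full charge of substrate for the time in the vessel, 2.29, which is twice that rate constant times that time. Let f be the substrate as a fraction of the charge. In the blue tank, the steady-state balance on side product makes its weight over the target equal to Nf, so the share is the reciprocal of one plus Nf. In the violet flask, if target grows at a steady pace, its average over the run is half its final amount, so Nf is halved, with f now a mean.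

For f, the balance on intermediate B in the blue tank gives 31.2% of the substrate level. I guess that the branch through intermediate A holds as much, and I use the resulting f of 0.616 for both vessels. That gives 41.5% for blue and 58.6% for violet. The gap of 17 percentage points is far wider than the margin, so I charge violet.

The forecast also names violet, with 43% for blue and 58% for violet, on the ground that “the flask starts with almost no target while substrate is at its highest”. My figure lies below its figure for blue and above it for violet.

The simulation gives 42.9% for blue and 56.7% for violet, so violet is best. The blue outlet reads 58.1% of the substrate charged, and N with that fraction gives 42.9%. Left ten times as long, the violet flask has a burn number of 22.9, and the halved rule with my f gives 12.4%. After 250 h, the violet flask stands at 11.4%.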